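**Plan**

1. Numbering used below: ring A positions 1 OMe, 2 H, 3 CO2H, 4 ether O, 5 OH, 6 Cl; ring B positions 1 ether O, 2 H, 3 CH3, 4 H, 5 OH, 6 CO2H.
2. Retrosynthesis: the three benzyl groups and the oxidation level of the ring A carboxyl (carried as a dioxolane-masked aldehyde) are adjusted last. Ring B is then cut at its 1–6 and 2–3 bonds: positions 6, 5, 4 and 3 (CO2R, OR, H, CH3) are C-3 to C-6 of a 4-oxy-6-methyl-2-pyrone-3-carboxylate, positions 1 and 2 are an ethynyl ether on the ring A oxygen, and the pyrone O-1/C-2 unit leaves as CO2.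
3. The ynol ether goes back through its 1,2-dichlorovinyl ether (trichloroethylene) to a salicylaldehyde, whose formyl carbon comes from ortho-formylation of a phenol derived from 2-chloro-1,3-dimethoxybenzene. The pyrone is cut into dibenzyl malonate and acetylketene.
4. Forward order: ring A is bought as a benzene and substituted (steps 1–8), the pyrone ring is closed (steps 9–10), ring B is built on the ether oxygen as the last ring (step 11), then acetal hydrolysis, oxidation and debenzylation follow (steps 12–14).
5. Stereochemistry: the target has no stereocentre; the E geometry of the vinyl ether and the bridgeheads of the transient cycloadduct are erased later.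

Key step: step 11

Remark: the ring B benzyl ester is assumed to ionise under BCl3 like the benzyl ethers once the neighbouring phenol oxygen is boron-bound; compounds 1, 8, 14 and 15 are taken as purchasable.

**Route**

Step 1
Reactants: 1 2-chloro-1,3-dimethoxybenzene
Product: 2 3-chloro-2,4-dimethoxybenzaldehyde
Conditions: Cl2CHOMe, TiCl4, CH2Cl2, 0 °C to rt; then ice-water
Reagents that add atoms: dichloromethyl methyl ether, COC(Cl)Cl; water, O
Why: Rieche formylation should attack the only kind of ring position that is ortho to one methoxy group and para to the other, since the remaining position is meta to both donors.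

Step 2
Reactants: 2 3-chloro-2,4-dimethoxybenzaldehyde
Product: 3 3-chloro-2-hydroxy-4-methoxybenzaldehyde
Conditions: BCl3, CH2Cl2, −78 to 0 °C; then H2O
Reagents that add atoms: none
Why: Chelation-directed Lewis-acid demethylation: BCl3 bound to the formyl oxygen should cleave only the ortho methoxy group through a six-membered boron chelate and leave the 4-methoxy group intact.

Step 3
Reactants: 3 3-chloro-2-hydroxy-4-methoxybenzaldehyde
Product: 4 2-(benzyloxy)-3-chloro-4-methoxybenzaldehyde
Conditions: BnBr, K2CO3, DMF, 60 °C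
Reagents that add atoms: benzyl bromide, BrCc1ccccc1
Why: Williamson etherification of the only phenol installs the benzyl group that protects the oxygen at position 5 of ring A until the last step.

Step 4
Reactants: 4 2-(benzyloxy)-3-chloro-4-methoxybenzaldehyde
Product: 6 2-(benzyloxy)-3-chloro-4-methoxyphenol, via aryl formate 5 (not isolated)
Conditions: mCPBA, CH2Cl2, rt; NaHCO3 wash; then K2CO3 (cat.), MeOH, rt
Reagents that add atoms: meta-chloroperoxybenzoic acid, O=C(OO)c1cccc(Cl)c1
Why: Dakin-type Baeyer–Villiger oxidation, in which the electron-rich aryl group (ortho and para alkoxy) should migrate in preference to hydride, followed by base-catalysed methanolysis of the formate.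

Step 5
Reactants: 6 2-(benzyloxy)-3-chloro-4-methoxyphenol
Product: 7 3-(benzyloxy)-4-chloro-2-hydroxy-5-methoxybenzaldehyde
Conditions: MgCl2, Et3N, (CH2O)n, MeCN, reflux; then 1 M HCl
Reagents that add atoms: paraformaldehyde (as formaldehyde), C=O
Why: Magnesium-phenoxide-directed ortho-formylation should deliver formaldehyde to the single free ortho position, and a second formaldehyde accepts hydride from the bound hydroxymethyl intermediate to give the aldehyde whose carbon becomes the carboxyl carbon at position 3 of ring A.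

Step 6
Reactants: 7 3-(benzyloxy)-4-chloro-2-hydroxy-5-methoxybenzaldehyde; 8 trichloroethylene
Product: 9 3-(benzyloxy)-4-chloro-2-{[(E)-1,2-dichloroethenyl]oxy}-5-methoxybenzaldehyde
Conditions: K2CO3, DMF, 70 °C
Reagents that add atoms: none
Why: Nucleophilic O-vinylation: base converts trichloroethylene into dichloroacetylene, to which the phenoxide adds anti to give the E dichlorovinyl ether, so the second carbon–oxygen bond of the future diaryl ether is made at a small sp carbon and not at a crowded arene.

Step 7
Reactants: 9 3-(benzyloxy)-4-chloro-2-{[(E)-1,2-dichloroethenyl]oxy}-5-methoxybenzaldehyde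
Product: 10 2-[3-(benzyloxy)-4-chloro-2-{[(E)-1,2-dichloroethenyl]oxy}-5-methoxyphenyl]-1,3-dioxolane
Conditions: HOCH2CH2OH, p-TsOH (cat.), PhMe, reflux, azeotropic removal of water
Reagents that add atoms: ethylene glycol, OCCO
Why: Acid-catalysed acetalisation masks the aldehyde against n-BuLi, and the chlorine-deactivated vinyl ether and the benzyl ether should tolerate the acid.

Step 8
Reactants: 10 2-[3-(benzyloxy)-4-chloro-2-{[(E)-1,2-dichloroethenyl]oxy}-5-methoxyphenyl]-1,3-dioxolane
Product: 13 2-[3-(benzyloxy)-4-chloro-2-(ethynyloxy)-5-methoxyphenyl]-1,3-dioxolane, via chloroethynyl ether 11 (not isolated), via lithium acetylide 12 (not isolated)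
Conditions: n-BuLi (2.3 equiv), THF, −78 to −40 °C; then H2O, −78 °C; used at once
Reagents that add atoms: none
Why: Standard conversion of a dichlorovinyl ether into an ynol ether by β-elimination of HCl, lithium–chlorine exchange and protonation of the acetylide; at this temperature n-BuLi should leave the aryl chloride, acetal and benzyl ether alone.

Step 9
Reactants: 14 dibenzyl malonate; 15 2,2,6-trimethyl-4H-1,3-dioxin-4-one
Product: 17 benzyl 4-hydroxy-6-methyl-2-oxo-2H-pyran-3-carboxylate, via acetoacetylmalonate 16 (not isolated)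
Conditions: 14, NaH, PhMe, rt; then 15, 110 °C; then 1 M HCl
Reagents that add atoms: none
Why: Retro-[4+2] fragmentation of the dioxinone gives acetylketene, which C-acylates the malonate enolate, and the enol oxygen of the new methyl ketone then lactonises onto one benzyl ester with loss of BnOH, as in the diketene–malonate pyrone synthesis.

Step 10
Reactants: 17 benzyl 4-hydroxy-6-methyl-2-oxo-2H-pyran-3-carboxylate
Product: 18 benzyl 4-(benzyloxy)-6-methyl-2-oxo-2H-pyran-3-carboxylate
Conditions: BnOH, PPh3, DIAD, THF, 0 °C to rt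
Reagents that add atoms: benzyl alcohol, OCc1ccccc1
Why: Mitsunobu alkylation of the acidic vinylogous acid, which for 4-hydroxy-2-pyrones should go to the 4-oxygen, while C-3 is blocked against C-alkylation by the ester.

Step 11
Reactants: 13 2-[3-(benzyloxy)-4-chloro-2-(ethynyloxy)-5-methoxyphenyl]-1,3-dioxolane; 18 benzyl 4-(benzyloxy)-6-methyl-2-oxo-2H-pyran-3-carboxylate
Product: 20 benzyl 2-(benzyloxy)-6-[2-(benzyloxy)-3-chloro-6-(1,3-dioxolan-2-yl)-4-methoxyphenoxy]-4-methylbenzoate, via bridged lactone 19 (not isolated)
Conditions: 18 (1.5 equiv), PhMe (1 M), 120 °C, sealed tube, BHT (cat.)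
Reagents that add atoms: none
Why: The electron-rich ethynyl ether 13, whose largest HOMO coefficient lies on the terminal CH, should add across C-3 and C-6 of the electron-poor pyrone 18 in an asynchronous inverse-electron-demand [4+2] cycloaddition to give bridged lactone 19, which then expels CO2 by retro-[4+2] at the same temperature and leaves ring B at the benzene oxidation level. The closest known reaction type is the inverse-demand Diels–Alder/decarboxylation sequence of 2-pyrone-3-carboxylates with ynol ethers, ynamines and ketene acetals, applied here to a 4-alkoxy-6-methyl pyrone and an aryl ethynyl ether. Ring B is closed by intermolecular [4+2] annulation, which forms its 1–6 bond (oxygenated alkyne carbon to pyrone C-3) and its 2–3 bond (alkyne CH to pyrone C-6) in one operation. No stereocentre is set, because both bridgeheads of racemic 19 become aromatic carbons. The step needs regioselectivity, which the C-3 ester secures by making C-6 the electrophilic terminus of the diene, so the polarised alkyne can only place its aryloxy carbon next to the ester. It also needs the cycloaddition to outrun self-reaction of 13, which is favoured by the absence of a retro-ene path to a ketene in an aryl ynol ether, by the excess of 18 and by the high concentration.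

Step 12
Reactants: 20 benzyl 2-(benzyloxy)-6-[2-(benzyloxy)-3-chloro-6-(1,3-dioxolan-2-yl)-4-methoxyphenoxy]-4-methylbenzoate
Product: 21 benzyl 2-(benzyloxy)-6-[2-(benzyloxy)-3-chloro-6-formyl-4-methoxyphenoxy]-4-methylbenzoate
Conditions: 1 M HCl, THF, rt
Reagents that add atoms: water, O
Why: Acid-catalysed acetal hydrolysis frees the aldehyde at position 3 of ring A, and the benzyl ester, benzyl ethers and diaryl ether are inert to dilute aqueous acid.

Step 13
Reactants: 21 benzyl 2-(benzyloxy)-6-[2-(benzyloxy)-3-chloro-6-formyl-4-methoxyphenoxy]-4-methylbenzoate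
Product: 22 3-(benzyloxy)-2-{3-(benzyloxy)-2-[(benzyloxy)carbonyl]-5-methylphenoxy}-4-chloro-5-methoxybenzoic acid
Conditions: NaClO2, NaH2PO4, 2-methyl-2-butene, t-BuOH/THF/H2O, rt
Reagents that add atoms: sodium chlorite, [Na+].[O-]Cl=O
Why: Pinnick oxidation converts the aryl aldehyde into the acid, and the alkene scavenger removes HOCl before it can chlorinate the still fully protected rings.

Step 14
Reactants: 22 3-(benzyloxy)-2-{3-(benzyloxy)-2-[(benzyloxy)carbonyl]-5-methylphenoxy}-4-chloro-5-methoxybenzoic acid
Product: 23 2-(2-carboxy-3-hydroxy-5-methylphenoxy)-4-chloro-3-hydroxy-5-methoxybenzoic acid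
Conditions: BCl3 (excess), C6HMe5, CH2Cl2, −78 to 0 °C; then H2O
Reagents that add atoms: none
Why: Lewis-acid debenzylation with pentamethylbenzene as a non-basic benzyl cation trap should remove both benzyl ethers and the benzyl ester, spare the aryl chloride, and leave the unchelated methyl ether at position 1 of ring A in place at low temperature.

**Compound list**

1 | 2-chloro-1,3-dimethoxybenzene | COc1cccc(OC)c1Cl | starting material
2 | 3-chloro-2,4-dimethoxybenzaldehyde | COc1ccc(C=O)c(OC)c1Cl | intermediate
3 | 3-chloro-2-hydroxy-4-methoxybenzaldehyde | COc1ccc(C=O)c(O)c1Cl | intermediate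
4 | 2-(benzyloxy)-3-chloro-4-methoxybenzaldehyde | COc1ccc(C=O)c(OCc2ccccc2)c1Cl | intermediate
5 | 2-(benzyloxy)-3-chloro-4-methoxyphenyl formate | COc1ccc(OC=O)c(OCc2ccccc2)c1Cl | intermediate
6 | 2-(benzyloxy)-3-chloro-4-methoxyphenol | COc1ccc(O)c(OCc2ccccc2)c1Cl | intermediate
7 | 3-(benzyloxy)-4-chloro-2-hydroxy-5-methoxybenzaldehyde | COc1cc(C=O)c(O)c(OCc2ccccc2)c1Cl | intermediate
8 | trichloroethylene | ClC=C(Cl)Cl | starting material
9 | 3-(benzyloxy)-4-chloro-2-{[(E)-1,2-dichloroethenyl]oxy}-5-methoxybenzaldehyde | COc1cc(C=O)c(O/C(Cl)=C\Cl)c(OCc2ccccc2)c1Cl | intermediate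
10 | 2-[3-(benzyloxy)-4-chloro-2-{[(E)-1,2-dichloroethenyl]oxy}-5-methoxyphenyl]-1,3-dioxolane | COc1cc(C2OCCO2)c(O/C(Cl)=C\Cl)c(OCc2ccccc2)c1Cl | intermediate
11 | 2-{3-(benzyloxy)-4-chloro-2-[(chloroethynyl)oxy]-5-methoxyphenyl}-1,3-dioxolane | COc1cc(C2OCCO2)c(OC#CCl)c(OCc2ccccc2)c1Cl | intermediate
12 | lithium 2-[2-(benzyloxy)-3-chloro-6-(1,3-dioxolan-2-yl)-4-methoxyphenoxy]ethyn-1-ide | COc1cc(C2OCCO2)c(OC#C[Li])c(OCc2ccccc2)c1Cl | intermediate
13 | 2-[3-(benzyloxy)-4-chloro-2-(ethynyloxy)-5-methoxyphenyl]-1,3-dioxolane | COc1cc(C2OCCO2)c(OC#C)c(OCc2ccccc2)c1Cl | intermediate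
14 | dibenzyl malonate | O=C(CC(=O)OCc1ccccc1)OCc1ccccc1 | starting material
15 | 2,2,6-trimethyl-4H-1,3-dioxin-4-one | CC1=CC(=O)OC(C)(C)O1 | starting material
16 | dibenzyl 2-(3-oxobutanoyl)propanedioate | CC(=O)CC(=O)C(C(=O)OCc1ccccc1)C(=O)OCc1ccccc1 | intermediate
17 | benzyl 4-hydroxy-6-methyl-2-oxo-2H-pyran-3-carboxylate | CC1=CC(O)=C(C(=O)OCc2ccccc2)C(=O)O1 | intermediate
18 | benzyl 4-(benzyloxy)-6-methyl-2-oxo-2H-pyran-3-carboxylate | CC1=CC(OCc2ccccc2)=C(C(=O)OCc2ccccc2)C(=O)O1 | intermediate
19 | benzyl 5-(benzyloxy)-8-[2-(benzyloxy)-3-chloro-6-(1,3-dioxolan-2-yl)-4-methoxyphenoxy]-1-methyl-3-oxo-2-oxabicyclo[2.2.2]octa-5,7-diene-4-carboxylate (racemic) | COc1cc(C2OCCO2)c(OC2=CC3(C)OC(=O)C2(C(=O)OCc2ccccc2)C(OCc2ccccc2)=C3)c(OCc2ccccc2)c1Cl | intermediate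
20 | benzyl 2-(benzyloxy)-6-[2-(benzyloxy)-3-chloro-6-(1,3-dioxolan-2-yl)-4-methoxyphenoxy]-4-methylbenzoate | COc1cc(C2OCCO2)c(Oc2cc(C)cc(OCc3ccccc3)c2C(=O)OCc2ccccc2)c(OCc2ccccc2)c1Cl | intermediate
21 | benzyl 2-(benzyloxy)-6-[2-(benzyloxy)-3-chloro-6-formyl-4-methoxyphenoxy]-4-methylbenzoate | COc1cc(C=O)c(Oc2cc(C)cc(OCc3ccccc3)c2C(=O)OCc2ccccc2)c(OCc2ccccc2)c1Cl | intermediate
22 | 3-(benzyloxy)-2-{3-(benzyloxy)-2-[(benzyloxy)carbonyl]-5-methylphenoxy}-4-chloro-5-methoxybenzoic acid | COc1cc(C(=O)O)c(Oc2cc(C)cc(OCc3ccccc3)c2C(=O)OCc2ccccc2)c(OCc2ccccc2)c1Cl | intermediate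
23 | 2-(2-carboxy-3-hydroxy-5-methylphenoxy)-4-chloro-3-hydroxy-5-methoxybenzoic acid | COc1cc(C(=O)O)c(Oc2cc(C)cc(O)c2C(=O)O)c(O)c1Cl | target

**Step count**

Total: 14 steps (ring A branch 8, pyrone branch 2, union and endgame 4).
Longest linear sequence: 12 steps (steps 1–8, then 11–14).

**Steps most likely to fail**

1. Step 11. The cycloaddition may be outrun by hydration or oligomerisation of the terminal ynol ether, because the 4-benzyloxy and 6-methyl groups make pyrone 18 a weak diene. The fallback joins the two rings by nucleophilic aromatic substitution instead and sets out from salicylaldehyde 7. Purchased 2,6-difluoro-4-methylbenzaldehyde F1 is treated with BnOH/NaH (THF, 0 °C) to replace one fluoride and give 2-(benzyloxy)-6-fluoro-4-methylbenzaldehyde F2. The phenoxide of 7 (Cs2CO3, DMSO, 100 °C) then displaces the remaining fluoride, which is activated by the ortho formyl group, to give 3-(benzyloxy)-2-[3-(benzyloxy)-2-formyl-5-methylphenoxy]-4-chloro-5-methoxybenzaldehyde F3. Pinnick oxidation (NaClO2, NaH2PO4, 2-methyl-2-butene) of both formyl groups gives 3-(benzyloxy)-2-[3-(benzyloxy)-2-carboxy-5-methylphenoxy]-4-chloro-5-methoxybenzoic acid F4. BCl3/C6HMe5 as in step 14 removes the two benzyl ethers and returns to the route at target 23.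

2. Step 8. Benzylic or ring lithiation may compete with the elimination, and the terminal ynol ether may hydrate or polymerise during work-up and concentration. The fallback sets out from 10: the acetylide 12 is generated as before but silylated in the flask with i-Pr3SiCl to give 2-[3-(benzyloxy)-4-chloro-5-methoxy-2-({[tri(propan-2-yl)silyl]ethynyl}oxy)phenyl]-1,3-dioxolane F5, which should survive chromatography and storage. n-Bu4NF (THF, 0 °C) then releases the terminal alkyne immediately before the cycloaddition, so the route is rejoined at 13.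

3. Step 14. Ionisation of the benzyl ester may be incomplete at low temperature, or the methyl ether at position 1 of ring A may be lost on warming. The fallback sets out from 22 and changes the mode of cleavage from Lewis-acid ionisation to catalytic hydrogenolysis (H2, Pd/C, EtOAc, rt), which removes all three benzyl groups reductively and returns to 23. The aryl chloride, flanked by two oxygen substituents, should be reduced more slowly, and the reaction is stopped after uptake of three equivalents of hydrogen. No new compound is made.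

**Further compounds**

F1 | step 11 | 2,6-difluoro-4-methylbenzaldehyde | Cc1cc(F)c(C=O)c(F)c1
F2 | step 11 | 2-(benzyloxy)-6-fluoro-4-methylbenzaldehyde | Cc1cc(F)c(C=O)c(OCc2ccccc2)c1
F3 | step 11 | 3-(benzyloxy)-2-[3-(benzyloxy)-2-formyl-5-methylphenoxy]-4-chloro-5-methoxybenzaldehyde | COc1cc(C=O)c(Oc2cc(C)cc(OCc3ccccc3)c2C=O)c(OCc2ccccc2)c1Cl
F4 | step 11 | 3-(benzyloxy)-2-[3-(benzyloxy)-2-carboxy-5-methylphenoxy]-4-chloro-5-methoxybenzoic acid | COc1cc(C(=O)O)c(Oc2cc(C)cc(OCc3ccccc3)c2C(=O)O)c(OCc2ccccc2)c1Cl
F5 | step 8 | 2-[3-(benzyloxy)-4-chloro-5-methoxy-2-({[tri(propan-2-yl)silyl]ethynyl}oxy)phenyl]-1,3-dioxolane | COc1cc(C2OCCO2)c(OC#C[Si](C(C)C)(C(C)C)C(C)C)c(OCc2ccccc2)c1Cl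
F0 | step 14 | none | none
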